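## Retrosynthetic overview

1. The target is a dibenzofuran (rings A, B, C) whose ring C is a para-quinone methide (C4=O, exocyclic C1=C) fused at C1–C2 to a butenolide (ring D) bearing a 4-hydroxyphenyl group. Ring D is taken back to Friedel–Crafts alkylation and lactonisation of 4-methoxymandelic acid at C1/O2 of a 7,8-dimethoxy-3-phenyldibenzofuran-2,4-diol, followed by DDQ dehydrogenation and O-demethylation.
2. The strategy rests on ring A: a 7,8-dioxygenated benzo ring held to ring C only through two neighbouring atoms, C5a (bonded to O5) and C9a (bonded to C9b). This is the bonding pattern of an aryne, so cutting O5–C5a and C9a–C9b gives 4,5-dimethoxybenzyne and an ortho-iodophenol, and the same step closes furan ring B.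
3. The iodine of that phenol lies meta to both ring C ethers, where electrophilic iodination would not be expected to go (it should prefer C5, ortho and para to the ethers). It is therefore placed by directed lithiation ortho to a masked aldehyde, which a Baeyer–Villiger oxidation then turns into the phenol OH. The ring C ethers are isopropyl, which tolerate n-BuLi and are cleaved by BCl3 beside methyl ethers.
4. Ring order: ring C (from 2-bromoresorcinol, phenyl by Suzuki coupling), then rings A and B in the key step, then lactone ring D, then the quinone methide and the free phenols.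

Key step: step 6

Remark on the chemistry: the target has no stereocentre; 7–9 and 18–20 are racemic and the one stereocentre of 20 is removed in step 9. Dibenzofuran numbering (C1–C4, C4a, O5, C5a, C6–C9, C9a, C9b) is used for the ring-fused compounds.

## Route

Step 1
Reactants: 1 2-bromoresorcinol (2-bromobenzene-1,3-diol)
Product: 2 2-bromo-1,3-di(propan-2-yloxy)benzene
Conditions: 2-bromopropane (3 equiv), K2CO3, DMF, 70 °C
Reagents that add atoms: 2-bromopropane, CC(C)Br
Why: Williamson ether synthesis, in which both phenoxides are alkylated by the secondary bromide in DMF, the excess bromide making up for loss by elimination, while the aryl bromide is inert.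

Step 2
Reactants: 2 2-bromo-1,3-di(propan-2-yloxy)benzene; 3 phenylboronic acid
Product: 4 2,6-di(propan-2-yloxy)biphenyl
Conditions: Pd(OAc)2 (2 mol %), SPhos (4 mol %), K3PO4, toluene/H2O, 100 °C
Reagents that add atoms: none
Why: Suzuki–Miyaura coupling, for which the bulky electron-rich biarylphosphine SPhos is suited to oxidative addition and reductive elimination at a di-ortho-alkoxy aryl bromide, and the boronic acid has no ortho substituent.

Step 3
Reactants: 4 2,6-di(propan-2-yloxy)biphenyl
Product: 6 3-phenyl-2,4-di(propan-2-yloxy)benzaldehyde, via aryliminium chloride 5 (not isolated)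
Conditions: POCl3, DMF, 80 °C; then H2O
Reagents that add atoms: N,N-dimethylformamide, CN(C)C=O; water, O
Why: Vilsmeier–Haack formylation, in which the chloroiminium ion attacks the ring position ortho to one and para to the other alkoxy group (the two such positions are equivalent by symmetry, and the unsubstituted phenyl ring is not activated) and hydrolysis of iminium salt 5 gives the aldehyde.

Step 4
Reactants: 6 3-phenyl-2,4-di(propan-2-yloxy)benzaldehyde
Product: 10 6-iodo-3-phenyl-2,4-di(propan-2-yloxy)benzaldehyde, via lithium α-amino alkoxide 7 (not isolated), via ortho-lithiated α-amino alkoxide 8 (not isolated), via iodinated α-amino alkoxide 9 (not isolated)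
Conditions: Me2NCH2CH2N(Me)Li (from N,N,N'-trimethylethylenediamine and n-BuLi), THF, −20 °C; n-BuLi (3 equiv), −20 °C; I2, −78 °C to rt; H2O
Reagents that add atoms: iodine, II
Why: Directed ortho-metalation through in situ α-amino alkoxide protection of the aldehyde, in which the chelating dimethylaminoethyl arm of 7 brings n-BuLi to C6, the only C–H ortho to the masked aldehyde, whereas the hindered isopropoxy groups are weak directors (the one at C4 turns its alkyl group toward C5), and iodine quench followed by hydrolysis returns the aldehyde.

Step 5
Reactants: 10 6-iodo-3-phenyl-2,4-di(propan-2-yloxy)benzaldehyde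
Product: 12 6-iodo-3-phenyl-2,4-di(propan-2-yloxy)phenol, via aryl formate 11 (not isolated)
Conditions: mCPBA, CH2Cl2, 0 °C to rt; then K2CO3 (cat.), MeOH, rt
Reagents that add atoms: 3-chloroperoxybenzoic acid, OOC(=O)c1cccc(Cl)c1
Why: Baeyer–Villiger oxidation (Dakin-type), in which the aryl group made electron-rich by ortho and para alkoxy donors migrates in the Criegee intermediate to give formate 11, and mild methanolysis frees the phenol without touching the aryl iodide or the ethers.

Step 6
Reactants: 12 6-iodo-3-phenyl-2,4-di(propan-2-yloxy)phenol; 13 4,5-dimethoxy-2-(trimethylsilyl)phenyl trifluoromethanesulfonate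
Product: 16 7,8-dimethoxy-3-phenyl-2,4-di(propan-2-yloxy)dibenzofuran, via 4,5-dimethoxybenzyne 14 (not isolated), via iodo diaryl ether 15 (not isolated)
Conditions: CsF (3 equiv), MeCN, rt; then Pd(OAc)2 (5 mol %), PCy3 (10 mol %), 100 °C, same pot
Reagents that add atoms: none
Why: Fluoride removes the silyl group of 13 and triflate leaves, giving the symmetrical aryne 14; the cesium phenoxide of 12 adds to it and the resulting aryl anion is protonated by the medium, which makes the O5–C5a bond and ether 15. Zerovalent palladium, formed in the pot from Pd(OAc)2 and PCy3, then inserts into the C–I bond, the divalent palladium species ArPdI(PCy3) palladates an ortho C–H of the dimethoxyphenoxy ring by concerted metalation–deprotonation with fluoride or acetate as base, and reductive elimination from the six-membered palladacycle makes the C9a–C9b bond. The closest known reaction type is the one-pot aryne O-arylation of 2-iodophenols followed by palladium-catalysed intramolecular direct arylation to dibenzofurans. Furan ring B is closed in this second event as a five-membered ring by biaryl C–C bond formation, with the new ether oxygen as the tether, and no stereocentre is formed. Two selectivities are needed: the site of phenoxide addition does not matter because the two aryne carbons are equivalent, and of the two ortho C–H bonds of the 3,4-dimethoxyphenoxy ring the one flanked by hydrogen should be palladated in preference to the one flanked by a methoxy group, which gives the 7,8- and not the 8,9-dimethoxy pattern. The iodine set at C6 of 12 in step 4 fixes C9b and leaves C1 free for step 8.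

Step 7
Reactants: 16 7,8-dimethoxy-3-phenyl-2,4-di(propan-2-yloxy)dibenzofuran
Product: 17 7,8-dimethoxy-3-phenyldibenzofuran-2,4-diol
Conditions: BCl3 (4 equiv), CH2Cl2, −78 to 0 °C; then H2O
Reagents that add atoms: none
Why: Lewis acid ether cleavage, in which BCl3 removes a secondary isopropyl group from an aryl ether much faster than a methyl group, so both isopropyl ethers should fall while the two ring A methyl ethers stay, and aqueous work-up frees the phenols.

Step 8
Reactants: 17 7,8-dimethoxy-3-phenyldibenzofuran-2,4-diol; 18 4-methoxymandelic acid (racemic)
Product: 20 4-hydroxy-7,8-dimethoxy-3-phenyldibenzofuran bridged from C1 to C2 by –CH(4-methoxyphenyl)–C(=O)–O– (benzofuran-2(3H)-one type lactone; racemic), via arylacetic acid 19 (not isolated)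
Conditions: TsOH·H2O (20 mol %), toluene, 100 °C, Dean–Stark
Reagents that add atoms: none
Why: Acid-catalysed Friedel–Crafts alkylation and lactonisation (the mandelic acid–phenol route to 3-arylbenzofuran-2(3H)-ones), in which the 4-methoxybenzylic cation from 18 attacks C1, the only free carbon of ring C and the one ortho to the C2 hydroxyl and para to the C4 hydroxyl, and acid 19 closes the five-membered lactone on the C2 hydroxyl; the new stereocentre forms as a racemate and is removed in step 9.

Step 9
Reactants: 20 the racemic lactone from step 8
Product: 21 7,8-dimethoxy-3-phenyldibenzofuran-4(1H)-one with an exocyclic C1=C double bond to the carbon bearing 4-methoxyphenyl, that carbon joined through C(=O)–O to C2 (butenolide ring D, C2=C3 double bond)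
Conditions: DDQ (1.1 equiv), 1,4-dioxane, rt
Reagents that add atoms: none
Why: DDQ dehydrogenation, in which loss of the doubly benzylic lactone α-hydrogen and of the hydrogen of the para C4 hydroxyl gives the para-quinone methide conjugated with the lactone carbonyl, a known conversion of 6-hydroxy-3-arylbenzofuran-2(3H)-ones, while the methyl ethers keep ring A and the aryl group from being oxidised.

Step 10
Reactants: 21 the trimethyl ether quinone methide from step 9
Product: 22 target CNP0139113.0 (as 21, with hydroxyl groups at C7, C8 and on the 4-position of the aryl group)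
Conditions: BBr3 (8 equiv), CH2Cl2, −78 °C to rt; then H2O
Reagents that add atoms: none
Why: BBr3 cleavage of the three aryl methyl ethers, in which any hydrogen bromide added across the quinone methide gives a para-hydroxybenzylic bromide that should lose HBr again on aqueous work-up, and the lactone should not be cleaved at these temperatures.

## Compound list

1 | 2-bromoresorcinol | Oc1cccc(O)c1Br | starting material
2 | 2-bromo-1,3-di(propan-2-yloxy)benzene | CC(C)Oc1cccc(OC(C)C)c1Br | intermediate
3 | phenylboronic acid | OB(O)c1ccccc1 | starting material
4 | 2,6-di(propan-2-yloxy)biphenyl | CC(C)Oc1cccc(OC(C)C)c1-c1ccccc1 | intermediate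
5 | N-{[3-phenyl-2,4-di(propan-2-yloxy)phenyl]methylidene}-N-methylmethanaminium chloride (not isolated) | C[N+](C)=Cc1ccc(OC(C)C)c(-c2ccccc2)c1OC(C)C.[Cl-] | intermediate
6 | 3-phenyl-2,4-di(propan-2-yloxy)benzaldehyde | O=Cc1ccc(OC(C)C)c(-c2ccccc2)c1OC(C)C | intermediate
7 | lithium α-amino alkoxide of 6 with N,N,N'-trimethylethylenediamine (racemic, not isolated) | [Li+].[O-]C(N(C)CCN(C)C)c1ccc(OC(C)C)c(-c2ccccc2)c1OC(C)C | intermediate
8 | C6-lithiated α-amino alkoxide (racemic, not isolated) | [Li+].[O-]C(N(C)CCN(C)C)c1c([Li])cc(OC(C)C)c(-c2ccccc2)c1OC(C)C | intermediate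
9 | C6-iodinated α-amino alkoxide (racemic, not isolated) | [Li+].[O-]C(N(C)CCN(C)C)c1c(I)cc(OC(C)C)c(-c2ccccc2)c1OC(C)C | intermediate
10 | 6-iodo-3-phenyl-2,4-di(propan-2-yloxy)benzaldehyde | O=Cc1c(I)cc(OC(C)C)c(-c2ccccc2)c1OC(C)C | intermediate
11 | 6-iodo-3-phenyl-2,4-di(propan-2-yloxy)phenyl formate (not isolated) | O=COc1c(I)cc(OC(C)C)c(-c2ccccc2)c1OC(C)C | intermediate
12 | 6-iodo-3-phenyl-2,4-di(propan-2-yloxy)phenol | Oc1c(I)cc(OC(C)C)c(-c2ccccc2)c1OC(C)C | intermediate
13 | 4,5-dimethoxy-2-(trimethylsilyl)phenyl trifluoromethanesulfonate | COc1cc(OS(=O)(=O)C(F)(F)F)c(cc1OC)[Si](C)(C)C | starting material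
14 | 4,5-dimethoxybenzyne (not isolated) | COC1=CC#CC=C1OC | intermediate
15 | 1-(3,4-dimethoxyphenoxy)-6-iodo-3-phenyl-2,4-di(propan-2-yloxy)benzene (not isolated) | COc1ccc(Oc2c(I)cc(OC(C)C)c(-c3ccccc3)c2OC(C)C)cc1OC | intermediate
16 | 7,8-dimethoxy-3-phenyl-2,4-di(propan-2-yloxy)dibenzofuran | COc1cc2c(cc1OC)oc1c(OC(C)C)c(-c3ccccc3)c(OC(C)C)cc12 | intermediate
17 | 7,8-dimethoxy-3-phenyldibenzofuran-2,4-diol | COc1cc2c(cc1OC)oc1c(O)c(-c3ccccc3)c(O)cc12 | intermediate
18 | 4-methoxymandelic acid (racemic) | COc1ccc(cc1)C(O)C(O)=O | starting material
19 | 2-(2,4-dihydroxy-7,8-dimethoxy-3-phenyldibenzofuran-1-yl)-2-(4-methoxyphenyl)acetic acid (racemic, not isolated) | COc1ccc(cc1)C(C(O)=O)c1c(O)c(-c2ccccc2)c(O)c2oc3cc(OC)c(OC)cc3c12 | intermediate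
20 | lactone of 19 closed on the C2 oxygen, C4 hydroxyl free (racemic) | O=C1Oc2c(-c3ccccc3)c(O)c3oc4cc(OC)c(OC)cc4c3c2C1c1ccc(OC)cc1 | intermediate
21 | quinone methide lactone, trimethyl ether of the target | O=C1OC2=C(c3ccccc3)C(=O)c3oc4cc(OC)c(OC)cc4c3C2=C1c1ccc(OC)cc1 | intermediate
22 | CNP0139113.0 | O=C1OC2=C(c3ccccc3)C(=O)c3oc4cc(O)c(O)cc4c3C2=C1c1ccc(O)cc1 | target

## Step count and risks

Total step count: 10. Longest linear sequence: 10 steps (1 to 22); 3, 13 and 18 enter as commercial materials.

Steps most likely to fail:

Step 6. The palladation stage may stall on the crowded, electron-rich ether (loss of iodine by reduction instead of ring closure), or C–H palladation may take the ortho carbon next to the methoxy group. The fallback sets out from 12 and forms the C–C bond first. Suzuki–Miyaura coupling of 12 with 3,4-dimethoxyphenylboronic acid (Pd(OAc)2, SPhos, K3PO4, toluene/H2O) should give the biaryl phenol 6-(3,4-dimethoxyphenyl)-3-phenyl-2,4-di(propan-2-yloxy)phenol F1. A phenol-directed, palladium-catalysed oxidative C–H/C–O cyclisation (Pd(OAc)2, 3-nitropyridine, tert-butyl peroxybenzoate, C6F6/1,3-dimethyl-2-imidazolidinone, 90 °C) should then close ring B at the less hindered ortho carbon of the dimethoxyphenyl ring. The fallback comes back to the route at 16.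

Step 8. Acid ionisation of the electron-rich mandelic acid may lead to its self-condensation, or to alkylation of ring A (C6 or C9) instead of the bay carbon C1. The fallback sets out from 17 and uses a non-ionising electrophile delivered from oxygen. TiCl4 in CH2Cl2 converts the C2 hydroxyl into its aryloxytitanium trichloride, which should add through its only free ortho carbon, C1, to the ketone of methyl 2-(4-methoxyphenyl)-2-oxoacetate. Lactonisation should then give the tertiary carbinol lactone (20 with OH in place of the lactone α-hydrogen) F2. Acid-promoted loss of water (TsOH, toluene, heat) should give the quinone methide directly. The fallback comes back to the route at 21 and makes step 9 unnecessary.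

Step 10. Bromide addition to, or Lewis acid degradation of, the quinone methide lactone may compete with ether cleavage, or cleavage of the three ethers may stay incomplete. The fallback sets out from 20 and reverses the order of the last two operations. BBr3 in CH2Cl2 on the reduced lactone should give the tetrahydroxy lactone (20 with the three methoxy groups as hydroxyl groups, racemic) F3. Dehydrogenation with one equivalent of DDQ in dioxane, relying on the extended quinone methide being the favoured two-electron oxidation product, should then give the target. The fallback comes back to the route at 22.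

Further compounds
F1 | step 6 | 6-(3,4-dimethoxyphenyl)-3-phenyl-2,4-di(propan-2-yloxy)phenol | COc1ccc(cc1OC)-c1cc(OC(C)C)c(-c2ccccc2)c(OC(C)C)c1O
F2 | step 8 | lactone 20 bearing a hydroxyl group on the lactone α-carbon (racemic) | O=C1Oc2c(-c3ccccc3)c(O)c3oc4cc(OC)c(OC)cc4c3c2C1(O)c1ccc(OC)cc1
F3 | step 10 | lactone 20 with all three methyl ethers cleaved (racemic) | O=C1Oc2c(-c3ccccc3)c(O)c3oc4cc(O)c(O)cc4c3c2C1c1ccc(O)cc1
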